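**Plan**

- Retrosynthesis cuts C2–C3 of ring C first (carbenoid C–H insertion), then the O1–C2 ether bond (Mitsunobu), then the C6–prenyl bond (para-Claisen–Cope from a prenyl ether on the future O1) and the C5′–geranyl bond (arylcopper allylation).
- Enabling feature: C2 is the benzylic ether methine between O1 and ring B. As the CH2 of an O1 benzyl ether its two C–H bonds are activated by the oxygen and by electron-rich ring B, and they sit 1,6 to a diazo carbon (future C3) on the C4 carbonyl of ring A.
- Forward: rings A and B are bought as benzene rings (phloroacetophenone, 5-bromovanillin), decorated separately and joined through O1; ring C is the only ring made and closes in the third step from the end.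
- Stereochemistry: the single stereocentre C2 (S) is set in the ring closure by the chiral dirhodium carboxylate, which selects one of the two enantiotopic benzylic hydrogens; the E alkene comes in with geranyl bromide.
- Protection: O5 carries a triisopropylsilyl group (no C–H next to oxygen for the carbenoid to attack), O7, O3′ and O4′ carry methoxymethyl groups; buffered fluoride, then HCl/MeOH, release the target.

Key step: step 11

Abbreviations: prenyl = 3-methylbut-2-en-1-yl; geranyl = (2E)-3,7-dimethylocta-2,6-dien-1-yl; MOM = methoxymethyl; TIPS = triisopropylsilyl.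

The enantiomer of Rh2(PTTL)4 that delivers the (2S) product is used in step 11; the sense of induction should be confirmed on a simple model benzyl ether.

**Route**

Step 1
Reactants: 1 2′,4′,6′-trihydroxyacetophenone
Product: 2 1-[2,6-dihydroxy-4-(methoxymethoxy)phenyl]ethanone
Conditions: MOMCl (1.05 equiv), i-Pr2NEt, THF, 0 °C
Reagents that add atoms: chloromethyl methyl ether (MOMCl), COCCl
Why: Williamson-type O-alkylation should stop at the 4-mono ether, because the 4-hydroxyl is the most acidic and the only one not tied up in a hydrogen bond to the acetyl carbonyl.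

Step 2
Reactants: 2 1-[2,6-dihydroxy-4-(methoxymethoxy)phenyl]ethanone
Product: 3 1-[2-hydroxy-4-(methoxymethoxy)-6-(triisopropylsilyloxy)phenyl]ethanone
Conditions: TIPSCl (1.1 equiv), imidazole, DMF, rt
Reagents that add atoms: chlorotriisopropylsilane (TIPSCl), CC(C)[Si](Cl)(C(C)C)C(C)C
Why: Phenol silylation; the two ortho hydroxyls are equivalent, and once one is silylated the other is held in a strong chelate and is too hindered for a second bulky silyl group, so mono-protection is expected.

Step 3
Reactants: 3 1-[2-hydroxy-4-(methoxymethoxy)-6-(triisopropylsilyloxy)phenyl]ethanone; 4 3-methylbut-2-en-1-ol (prenol)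
Product: 5 1-[4-(methoxymethoxy)-2-(prenyloxy)-6-(triisopropylsilyloxy)phenyl]ethanone
Conditions: PPh3, DIAD, THF, 0 °C → rt
Reagents that add atoms: none
Why: Mitsunobu etherification of the acidic chelated phenol with a primary allylic alcohol proceeds by direct displacement at the alkoxyphosphonium carbon under neutral conditions that leave the aryl silyl ether intact.

Step 4
Reactants: 5 1-[4-(methoxymethoxy)-2-(prenyloxy)-6-(triisopropylsilyloxy)phenyl]ethanone
Product: 8 1-[6-hydroxy-4-(methoxymethoxy)-3-prenyl-2-(triisopropylsilyloxy)phenyl]ethanone, via ortho-dienone 6 (not isolated), via para-dienone 7 (not isolated)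
Conditions: N,N-diethylaniline, 195 °C, sealed tube, argon
Reagents that add atoms: none
Why: Aromatic Claisen rearrangement to the ortho carbon, Cope rearrangement on to the para carbon and tautomerisation (para-Claisen–Cope cascade, well known for prenyl ethers of 2-hydroxy-4,6-dialkoxyacetophenones) should place an unrearranged prenyl group between the two protected oxygens and free the phenol para to it.

Step 5
Reactants: 9 5-bromovanillin
Product: 10 3-bromo-4,5-dihydroxybenzaldehyde
Conditions: BBr3, CH2Cl2, −78 °C → rt; then H2O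
Reagents that add atoms: none
Why: Boron tribromide demethylation of an aryl methyl ether, in which bromide attacks the methyl group of the boron-complexed ether and the aldehyde and aryl bromide are untouched.

Step 6
Reactants: 10 3-bromo-4,5-dihydroxybenzaldehyde
Product: 11 3-bromo-4,5-bis(methoxymethoxy)benzaldehyde
Conditions: MOMCl (3 equiv), i-Pr2NEt, CH2Cl2, 0 °C → rt
Reagents that add atoms: chloromethyl methyl ether (MOMCl), COCCl
Why: Double Williamson-type O-alkylation of the catechol gives acetal protecting groups that tolerate the organolithium step and later direct and stabilise the ortho aryllithium.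

Step 7
Reactants: 11 3-bromo-4,5-bis(methoxymethoxy)benzaldehyde
Product: 12 [3-bromo-4,5-bis(methoxymethoxy)phenyl]methanol
Conditions: NaBH4, MeOH, 0 °C
Reagents that add atoms: none
Why: Borohydride reduction of the aldehyde removes the only electrophilic carbonyl before metalation and supplies the benzylic alcohol needed for the ether union.

Step 8
Reactants: 12 [3-bromo-4,5-bis(methoxymethoxy)phenyl]methanol; 13 geranyl bromide
Product: 16 [3-geranyl-4,5-bis(methoxymethoxy)phenyl]methanol, via dilithio alkoxide 14 (not isolated), via arylcopper alkoxide 15 (not isolated)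
Conditions: n-BuLi (2.2 equiv), THF, −78 °C; CuBr·SMe2 (1.1 equiv), −78 → −40 °C; 13, −40 → 0 °C; aq. NH4Cl
Reagents that add atoms: none
Why: The first equivalent of butyllithium masks the alcohol as its alkoxide, the second performs bromine–lithium exchange next to the chelating OMOM group, and the derived arylcopper should couple with the allylic bromide at its primary carbon (copper-mediated allylic substitution) with the E geometry retained.

Step 9
Reactants: 8 1-[6-hydroxy-4-(methoxymethoxy)-3-prenyl-2-(triisopropylsilyloxy)phenyl]ethanone; 16 [3-geranyl-4,5-bis(methoxymethoxy)phenyl]methanol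
Product: 17 1-{6-[3-geranyl-4,5-bis(methoxymethoxy)benzyloxy]-4-(methoxymethoxy)-3-prenyl-2-(triisopropylsilyloxy)phenyl}ethanone
Conditions: PPh3, DIAD, THF, 0 °C → rt
Reagents that add atoms: none
Why: Mitsunobu etherification joins the only free phenol of ring A (the future O1) to the primary benzylic alcohol without base, so the aryl silyl ether and the acetals are not endangered.

Step 10
Reactants: 17 1-{6-[3-geranyl-4,5-bis(methoxymethoxy)benzyloxy]-4-(methoxymethoxy)-3-prenyl-2-(triisopropylsilyloxy)phenyl}ethanone
Product: 20 2-diazo-1-{6-[3-geranyl-4,5-bis(methoxymethoxy)benzyloxy]-4-(methoxymethoxy)-3-prenyl-2-(triisopropylsilyloxy)phenyl}ethanone, via lithium enolate 18 (not isolated), via trifluoroacetyl diketone 19 (not isolated)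
Conditions: LiN(SiMe3)2 (1.1 equiv), THF, −78 °C; CF3CO2CH2CF3, −78 °C; cold 1 M HCl wash, crude 19 taken on; MsN3, Et3N, H2O (1 equiv), MeCN, rt
Reagents that add atoms: methanesulfonyl azide (MsN3), CS(=O)(=O)N=[N+]=[N-]
Why: Detrifluoroacetylative diazo transfer (a Regitz-type transfer to an activated ketone): the lithium enolate of the methyl ketone is C-acylated to a trifluoromethyl β-diketone, which accepts the diazo group from the sulfonyl azide and loses the trifluoroacetyl group as the N-acylsulfonamide, a sequence that is standard for aryl methyl ketones and needs no acid chloride or diazomethane.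

Step 11
Reactants: 20 2-diazo-1-{6-[3-geranyl-4,5-bis(methoxymethoxy)benzyloxy]-4-(methoxymethoxy)-3-prenyl-2-(triisopropylsilyloxy)phenyl}ethanone
Product: 21 (2S)-2-[3-geranyl-4,5-bis(methoxymethoxy)phenyl]-7-(methoxymethoxy)-6-prenyl-5-(triisopropylsilyloxy)chroman-4-one
Conditions: Rh2(PTTL)4, dirhodium tetrakis[N-phthaloyl-tert-leucinate] (2 mol %) of the handedness required for (2S)-21, CH2Cl2, 0 °C, 20 added over 4 h by syringe pump (final ca. 0.01 M)
Reagents that add atoms: none
Why: Loss of dinitrogen on the dirhodium core gives an electrophilic rhodium carbenoid at the future C3, which inserts into one C–H bond of the O1–CH2–aryl group through a concerted, asynchronous three-centre transition state with hydride-like transfer to the carbenoid carbon, forming C2–C3. The closest known reactions are the dirhodium-carboxylate-catalysed C–H insertions of ortho-alkoxyaryl diazoketones that give chroman-4-ones and the Rh2(PTTL)4-catalysed enantioselective insertions into benzylic C–H bonds of aryl benzyl ethers. Ring C closes as a six-membered ring by 1,6-insertion, the carbenoid carbon and the benzylic carbon being linked through C4, C4a, C8a and O1. C2 is the only new stereocentre and is controlled by the catalyst, whose phthalimido and tert-butyl groups wall in the carbenoid so that one of the two enantiotopic benzylic hydrogens is transferred preferentially. The step needs chemoselectivity for this C–H bond over oxonium ylide formation at O1 with 1,2-benzyl shift and over every other C–H bond or alkene. The substrate secures it because the benzylic C–H bonds are activated by O1 and by the para-alkoxy ring B, the aryl ether oxygen is a poor donor, O5 bears a bulky silyl group with no C–H next to oxygen, the MOM methylenes and the trisubstituted alkenes cannot reach the carbenoid through an unstrained ring, and slow addition at high dilution suppresses bimolecular reactions.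

Step 12
Reactants: 21 (2S)-2-[3-geranyl-4,5-bis(methoxymethoxy)phenyl]-7-(methoxymethoxy)-6-prenyl-5-(triisopropylsilyloxy)chroman-4-one
Product: 22 (2S)-2-[3-geranyl-4,5-bis(methoxymethoxy)phenyl]-5-hydroxy-7-(methoxymethoxy)-6-prenylchroman-4-one
Conditions: n-Bu4NF, AcOH (1:1), THF, 0 °C
Reagents that add atoms: none
Why: Fluoride-driven cleavage of the strained peri aryl silyl ether; the acetic acid buffer keeps phenoxide basicity low so that ring opening by β-elimination of O1, the path by which flavanones racemise, should not occur.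

Step 13
Reactants: 22 (2S)-2-[3-geranyl-4,5-bis(methoxymethoxy)phenyl]-5-hydroxy-7-(methoxymethoxy)-6-prenylchroman-4-one
Product: 23 target
Conditions: HCl (3 M aq), MeOH, 40 °C
Reagents that add atoms: none
Why: Acid-catalysed acetal methanolysis removes the three aryl MOM ethers, a deprotection with ample precedent on prenylated and geranylated flavanones, and C2 is not epimerised under mild acid.

**Compound list**

1 | 2′,4′,6′-trihydroxyacetophenone (phloroacetophenone) | CC(=O)c1c(O)cc(O)cc1O | starting material
2 | 1-[2,6-dihydroxy-4-(methoxymethoxy)phenyl]ethanone | CC(=O)c1c(O)cc(OCOC)cc1O | intermediate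
3 | 1-[2-hydroxy-4-(methoxymethoxy)-6-(triisopropylsilyloxy)phenyl]ethanone | CC(=O)c1c(O)cc(OCOC)cc1O[Si](C(C)C)(C(C)C)C(C)C | intermediate
4 | 3-methylbut-2-en-1-ol (prenol) | CC(C)=CCO | starting material
5 | 1-[4-(methoxymethoxy)-2-(3-methylbut-2-enyloxy)-6-(triisopropylsilyloxy)phenyl]ethanone | CC(=O)c1c(OCC=C(C)C)cc(OCOC)cc1O[Si](C(C)C)(C(C)C)C(C)C | intermediate
6 | ortho-dienone, 2-acetyl-5-(methoxymethoxy)-6-(2-methylbut-3-en-2-yl)-3-(triisopropylsilyloxy)cyclohexa-2,4-dien-1-one | CC(=O)C1=C(O[Si](C(C)C)(C(C)C)C(C)C)C=C(OCOC)C(C(C)(C)C=C)C1=O | intermediate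
7 | para-dienone, 2-acetyl-5-(methoxymethoxy)-4-(3-methylbut-2-enyl)-3-(triisopropylsilyloxy)cyclohexa-2,5-dien-1-one | CC(=O)C1=C(O[Si](C(C)C)(C(C)C)C(C)C)C(CC=C(C)C)C(OCOC)=CC1=O | intermediate
8 | 1-[6-hydroxy-4-(methoxymethoxy)-3-(3-methylbut-2-enyl)-2-(triisopropylsilyloxy)phenyl]ethanone | CC(=O)c1c(O)cc(OCOC)c(CC=C(C)C)c1O[Si](C(C)C)(C(C)C)C(C)C | intermediate
9 | 5-bromovanillin (3-bromo-4-hydroxy-5-methoxybenzaldehyde) | COc1cc(C=O)cc(Br)c1O | starting material
10 | 3-bromo-4,5-dihydroxybenzaldehyde | O=Cc1cc(O)c(O)c(Br)c1 | intermediate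
11 | 3-bromo-4,5-bis(methoxymethoxy)benzaldehyde | COCOc1cc(C=O)cc(Br)c1OCOC | intermediate
12 | [3-bromo-4,5-bis(methoxymethoxy)phenyl]methanol | COCOc1cc(CO)cc(Br)c1OCOC | intermediate
13 | geranyl bromide, (2E)-1-bromo-3,7-dimethylocta-2,6-diene | CC(C)=CCC/C(C)=C/CBr | starting material
14 | lithium [3-lithio-4,5-bis(methoxymethoxy)phenyl]methanolate | [Li]OCc1cc([Li])c(OCOC)c(OCOC)c1 | intermediate
15 | lithium [3-cuprio-4,5-bis(methoxymethoxy)phenyl]methanolate (arylcopper) | [Li]OCc1cc([Cu])c(OCOC)c(OCOC)c1 | intermediate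
16 | [3-geranyl-4,5-bis(methoxymethoxy)phenyl]methanol | CC(C)=CCC/C(C)=C/Cc1cc(CO)cc(OCOC)c1OCOC | intermediate
17 | 1-{6-[3-geranyl-4,5-bis(methoxymethoxy)benzyloxy]-4-(methoxymethoxy)-3-prenyl-2-(triisopropylsilyloxy)phenyl}ethanone | CC(C)=CCC/C(C)=C/Cc1cc(COc2cc(OCOC)c(CC=C(C)C)c(O[Si](C(C)C)(C(C)C)C(C)C)c2C(C)=O)cc(OCOC)c1OCOC | intermediate
18 | lithium enolate of 17, lithium 1-aryl-ethen-1-olate (aryl as in 17) | CC(C)=CCC/C(C)=C/Cc1cc(COc2cc(OCOC)c(CC=C(C)C)c(O[Si](C(C)C)(C(C)C)C(C)C)c2C(=C)O[Li])cc(OCOC)c1OCOC | intermediate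
19 | 4,4,4-trifluoro-1-aryl-butane-1,3-dione (aryl as in 17) | CC(C)=CCC/C(C)=C/Cc1cc(COc2cc(OCOC)c(CC=C(C)C)c(O[Si](C(C)C)(C(C)C)C(C)C)c2C(=O)CC(=O)C(F)(F)F)cc(OCOC)c1OCOC | intermediate
20 | 2-diazo-1-{6-[3-geranyl-4,5-bis(methoxymethoxy)benzyloxy]-4-(methoxymethoxy)-3-prenyl-2-(triisopropylsilyloxy)phenyl}ethanone | CC(C)=CCC/C(C)=C/Cc1cc(COc2cc(OCOC)c(CC=C(C)C)c(O[Si](C(C)C)(C(C)C)C(C)C)c2C(=O)C=[N+]=[N-])cc(OCOC)c1OCOC | intermediate
21 | (2S)-2-[3-geranyl-4,5-bis(methoxymethoxy)phenyl]-7-(methoxymethoxy)-6-prenyl-5-(triisopropylsilyloxy)chroman-4-one | CC(C)=CCC/C(C)=C/Cc1cc([C@@H]2CC(=O)c3c(cc(OCOC)c(CC=C(C)C)c3O[Si](C(C)C)(C(C)C)C(C)C)O2)cc(OCOC)c1OCOC | intermediate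
22 | (2S)-2-[3-geranyl-4,5-bis(methoxymethoxy)phenyl]-5-hydroxy-7-(methoxymethoxy)-6-prenylchroman-4-one | CC(C)=CCC/C(C)=C/Cc1cc([C@@H]2CC(=O)c3c(cc(OCOC)c(CC=C(C)C)c3O)O2)cc(OCOC)c1OCOC | intermediate
23 | (2S)-2-(3-geranyl-4,5-dihydroxyphenyl)-5,7-dihydroxy-6-prenylchroman-4-one | CC(C)=CCC/C(C)=C/Cc1cc([C@@H]2CC(=O)c3c(cc(O)c(CC=C(C)C)c3O)O2)cc(O)c1O | target

**Count**

Total steps: 13. Longest linear sequence: 9 steps (steps 1–4 and 9–13 from compound 1; equally steps 5–13 from compound 9).

**Steps most likely to fail**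

Step 11. The O1 lone pair may attack the carbenoid faster than the C–H bond does, and the resulting five-membered oxonium ylide would shift its benzyl group to carbon instead of closing ring C. Independently, an acceptor-only carbenoid may be too reactive for the catalyst to tell the two enantiotopic hydrogens apart well. The fallback builds the same protected flavanone by a chalcone route and resolves it; it sets out from 16 and 8 and returns at 21. Alcohol 16 is oxidised with MnO2 in CH2Cl2 to 3-geranyl-4,5-bis(methoxymethoxy)benzaldehyde F1. Aldol condensation of F1 with ketone 8 under pyrrolidine in ethanol (amine conditions that spare the aryl silyl ether) gives the 2′-hydroxychalcone F2. Intramolecular oxa-Michael addition of F2 (NaOAc, EtOH, reflux) gives the racemic 5-silyloxy flavanone F3. Kinetic resolution by asymmetric transfer hydrogenation with RuCl(p-cymene)[(R,R)-TsDPEN] and HCO2H–Et3N, stopped near half conversion, should reduce the (2R) enantiomer to the (2R,4R)-cis-flavan-4-ol F4 and leave the (2S) ketone, which is compound 21 and re-enters the route at step 12.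

Step 4. The ortho-dienone may tautomerise before the Cope shift and so fix a reversed 1,1-dimethylallyl group at the ortho carbon. The second shift into the crowded position between the OMOM and OTIPS groups may also be slow enough for thermal loss of the silyl group or decomposition to compete. The fallback avoids the rearrangement; it sets out from 2 and returns at 17. Direct C-prenylation of 2 (prenyl bromide, DBU, THF, rt) gives 1-[2,6-dihydroxy-4-(methoxymethoxy)-3-prenylphenyl]ethanone F5. Mitsunobu etherification of F5 with alcohol 16 (PPh3, DIAD, THF) should go to the less hindered hydroxyl, the one para to the prenyl group, and give 1-{6-[3-geranyl-4,5-bis(methoxymethoxy)benzyloxy]-2-hydroxy-4-(methoxymethoxy)-3-prenylphenyl}ethanone F6. Silylation of the remaining chelated hydroxyl (TIPSCl, imidazole, DMF, 40 °C) gives 17, and the route continues with step 10.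

Step 13. Protic acid may induce cyclisation of the prenyl or geranyl chain onto a neighbouring free phenol, add HCl or methanol across the trisubstituted alkenes, or slowly open ring C with partial loss of configuration. The fallback removes all protic acid; it sets out from 21 and returns at 23. Treatment of 21 with Me3SiOTf and 2,2′-bipyridyl in CH2Cl2 at 0 °C exchanges the three aryl MOM ethers for trimethylsilyl ethers and gives the (2S)-5-(triisopropylsilyloxy)-7,3′,4′-tris(trimethylsilyloxy) flavanone F7. A single treatment of F7 with n-Bu4NF/AcOH in THF at 0 °C then removes all four silyl groups and gives 23.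

**Further compounds**

F1 | step 11 | 3-geranyl-4,5-bis(methoxymethoxy)benzaldehyde | CC(C)=CCC/C(C)=C/Cc1cc(C=O)cc(OCOC)c1OCOC
F2 | step 11 | (E)-3-[3-geranyl-4,5-bis(methoxymethoxy)phenyl]-1-[6-hydroxy-4-(methoxymethoxy)-3-prenyl-2-(triisopropylsilyloxy)phenyl]prop-2-en-1-one | CC(C)=CCC/C(C)=C/Cc1cc(/C=C/C(=O)c2c(O)cc(OCOC)c(CC=C(C)C)c2O[Si](C(C)C)(C(C)C)C(C)C)cc(OCOC)c1OCOC
F3 | step 11 | racemic 2-[3-geranyl-4,5-bis(methoxymethoxy)phenyl]-7-(methoxymethoxy)-6-prenyl-5-(triisopropylsilyloxy)chroman-4-one | CC(C)=CCC/C(C)=C/Cc1cc(C2CC(=O)c3c(cc(OCOC)c(CC=C(C)C)c3O[Si](C(C)C)(C(C)C)C(C)C)O2)cc(OCOC)c1OCOC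
F4 | step 11 | (2R,4R)-2-[3-geranyl-4,5-bis(methoxymethoxy)phenyl]-7-(methoxymethoxy)-6-prenyl-5-(triisopropylsilyloxy)chroman-4-ol (cis) | CC(C)=CCC/C(C)=C/Cc1cc([C@H]2C[C@@H](O)c3c(cc(OCOC)c(CC=C(C)C)c3O[Si](C(C)C)(C(C)C)C(C)C)O2)cc(OCOC)c1OCOC
F5 | step 4 | 1-[2,6-dihydroxy-4-(methoxymethoxy)-3-(3-methylbut-2-enyl)phenyl]ethanone | CC(=O)c1c(O)cc(OCOC)c(CC=C(C)C)c1O
F6 | step 4 | 1-{6-[3-geranyl-4,5-bis(methoxymethoxy)benzyloxy]-2-hydroxy-4-(methoxymethoxy)-3-prenylphenyl}ethanone | CC(C)=CCC/C(C)=C/Cc1cc(COc2cc(OCOC)c(CC=C(C)C)c(O)c2C(C)=O)cc(OCOC)c1OCOC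
F7 | step 13 | (2S)-2-[3-geranyl-4,5-bis(trimethylsilyloxy)phenyl]-6-prenyl-5-(triisopropylsilyloxy)-7-(trimethylsilyloxy)chroman-4-one | CC(C)=CCC/C(C)=C/Cc1cc([C@@H]2CC(=O)c3c(cc(O[Si](C)(C)C)c(CC=C(C)C)c3O[Si](C(C)C)(C(C)C)C(C)C)O2)cc(O[Si](C)(C)C)c1O[Si](C)(C)C
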